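**Retrosynthetic overview**
1. Target ⇐ Luche reduction of a macrocyclic (E)-enal ⇐ amine-salt-catalysed aldol condensation of an acyclic dialdehyde (C9=C10); the only ring, eleven-membered, is closed here, in the last C–C bond-forming step.
2. Dialdehyde ⇐ acyclic bis-acetal carrying the cis-epoxide (Shi epoxidation, C5/C6), the side-chain allylic alcohol (Shi epoxidation, then titanocene isomerisation) and the C4 ester (CBS reduction of a cross-conjugated dienone, then acylation).
3. Dienone ⇐ (Z)-alkenyllithium (C5–C9 and C12) + (E)-Weinreb enamide (C1–C4, C10, C11, side chain).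
4. Enamide ⇐ HWE ⇐ Nef ⇐ iminium-catalysed Michael addition of nitromethane to citral, which sets the quaternary C1 as the first stereocentre.
5. Alkenyl iodide ⇐ Zhao iodo-olefination of 5,5-dimethoxypentanal.

Atom labels used below: ring atoms C1 (quaternary), C2=C3, C4 (O-acyl), C5 (methyl-bearing epoxide carbon), C6, C7, C8, C9 (bears C12, the CH2OH carbon), C10, C11; side chain C1'–C5' with the carbinol at C3'. Target configuration: 1S, 4R, 5S, 6S, 3'S; C2=C3 E; C8 and C11 cis across C9=C10.

Assumption: commercial citral (geranial/neral mixture) is used, and both isomers are taken to react through the same (E)-iminium ion because they interconvert via the dienamine, as for other β-alkyl-β-methyl enals.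

**Step 1**
Reactants: 1 citral (3,7-dimethylocta-2,6-dienal; E isomer drawn); 2 nitromethane
Product: 4 (S)-8,8-dimethoxy-2,6-dimethyl-6-(nitromethyl)oct-2-ene, via nitro aldehyde 3 (not isolated)
Conditions: (R)-α,α-diphenyl-2-pyrrolidinemethanol trimethylsilyl ether (20 mol%), PhCO2H (20 mol%), MeNO2 (10 equiv), MeOH, 23 °C, 72 h; then HC(OMe)3, p-TsOH·H2O (40 mol%), 23 °C
Reagents that add atoms: trimethyl orthoformate, COC(OC)OC
Why: Iminium-ion (Hayashi–Jørgensen type) Michael addition, in which the CPh2OSiMe3 arm of the (R)-catalyst shields one face of the (E)-iminium so that the nitronate adds to the opposite face of the β-carbon and sets the all-carbon quaternary centre as S, after which the aldehyde is capped as its dimethyl acetal in the same pot.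

**Step 2**
Reactants: 4
Product: 6 (S)-2-(2,2-dimethoxyethyl)-2,6-dimethylhept-5-enal, via sodium nitronate 5 (not isolated)
Conditions: NaOMe (1.1 equiv), MeOH, 0 °C; then added to aq. TiCl3 (4 equiv)/NH4OAc buffer (pH 5–6), THF, 0 → 23 °C
Reagents that add atoms: water, O
Why: Nef reaction in McMurry's reductive form, where TiCl3 reduces the nitronate to the imine, which hydrolyses to the aldehyde at a pH that spares the acetal, and the quaternary centre has no α-hydrogen to epimerise.

**Step 3**
Reactants: 6; 7 diethyl {2-[methoxy(methyl)amino]-2-oxoethyl}phosphonate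
Product: 8 (2E,4S)-4-(2,2-dimethoxyethyl)-N-methoxy-N,4,8-trimethylnona-2,7-dienamide
Conditions: LiCl, DBU, MeCN, 23 → 40 °C
Reagents that add atoms: none
Why: Horner–Wadsworth–Emmons olefination under Masamune–Roush conditions, in which the non-enolisable α-quaternary aldehyde gives the (E)-enamide (C2=C3) selectively without touching the acetal.

**Step 4**
Reactants: 9 methyl 5,5-dimethoxypentanoate
Product: 10 5,5-dimethoxypentanal
Conditions: i-Bu2AlH (1.05 equiv), CH2Cl2, −78 °C; aq. KNaC4H4O6
Reagents that add atoms: none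
Why: Partial ester reduction with i-Bu2AlH, whose tetrahedral aluminium hemiacetal is stable at −78 °C and releases the aldehyde only on work-up.

**Step 5**
Reactants: 10; 11 ethyltriphenylphosphonium iodide
Product: 15 (Z)-6-iodo-1,1-dimethoxyhept-5-ene, via ethylidene ylide 12 (not isolated), via iodophosphonium salt 13 (not isolated), via iodo ylide 14 (not isolated)
Conditions: 11, n-BuLi, THF, 23 °C; I2, −78 °C; NaN(SiMe3)2, −20 °C; then 10, −78 → −20 °C
Reagents that add atoms: iodine, II
Why: Zhao iodo-olefination (Wittig reaction of the α-iodoethylidene ylide), which under kinetic control places iodine cis to the alkyl chain (Z typically ≥ 10:1) and so fixes the geometry that later becomes the cis-epoxide.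

**Step 6**
Reactants: 15; 8
Product: 18 (5Z,8E,10S)-10-(2,2-dimethoxyethyl)-1,1-dimethoxy-6,10,14-trimethylpentadeca-5,8,13-trien-7-one, via alkenyllithium 16 (not isolated), via lithium hemiaminal 17 (not isolated)
Conditions: 15, t-BuLi (2.05 equiv), Et2O, −78 °C; then 8, THF, −78 → −10 °C; aq. NH4Cl
Reagents that add atoms: none
Why: Iodine–lithium exchange with retention of alkene geometry followed by Weinreb ketone synthesis, where the chelated adduct stops at single addition and conjugate addition is blocked by the adjacent quaternary carbon, so work-up gives the cross-conjugated (Z,E)-dienone.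

**Step 7**
Reactants: 18
Product: 19 (5Z,8E,10S)-10-(2,2-dimethoxyethyl)-12-[(2S)-3,3-dimethyloxiran-2-yl]-1,1-dimethoxy-6,10-dimethyldodeca-5,8-dien-7-one
Conditions: L-fructose-derived Shi ketone (ent-Shi ketone, 30 mol%), KHSO5 (as 2KHSO5·KHSO4·K2SO4), K2CO3, Bu4NHSO4, MeCN–(MeO)2CH2–aq. Na2B4O7 buffer (pH 10.5), 0 °C
Reagents that add atoms: potassium peroxymonosulfate, [K+].[O-]S(=O)(=O)OO
Why: Shi epoxidation, in which the chiral dioxirane attacks only the electron-rich side-chain alkene (both other alkenes are enone-deactivated) through the spiro transition state, and the L-fructose-derived ketone delivers oxygen to the face that gives the (S)-epoxide.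

**Step 8**
Reactants: 19
Product: 20 (5Z,7R,8E,10S)-10-(2,2-dimethoxyethyl)-12-[(2S)-3,3-dimethyloxiran-2-yl]-1,1-dimethoxy-6,10-dimethyldodeca-5,8-dien-7-ol
Conditions: (S)-2-methyl-CBS-oxazaborolidine (20 mol%), catecholborane (1.8 equiv), toluene, −78 °C
Reagents that add atoms: none
Why: Corey–Bakshi–Shibata reduction, in which the ketone binds boron anti to its bulkier α-methyl-alkenyl arm so that the (S)-oxazaborolidine delivers hydride 1,2 to the face that gives the (R)-carbinol at C4.

**Step 9**
Reactants: 20; 21 3-methylbut-2-enoyl chloride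
Product: 22 (5Z,7R,8E,10S)-10-(2,2-dimethoxyethyl)-12-[(2S)-3,3-dimethyloxiran-2-yl]-1,1-dimethoxy-6,10-dimethyldodeca-5,8-dien-7-yl 3-methylbut-2-enoate
Conditions: 21, pyridine, DMAP (cat.), CH2Cl2, 0 °C
Reagents that add atoms: none
Why: DMAP-catalysed acylation of the only free hydroxyl, with pyridine rather than a stronger base to avoid deconjugation of the senecioyl unit and with C4 untouched.

**Step 10**
Reactants: 22
Product: 23 (5Z,7R,8E,10S,13S)-10-(2,2-dimethoxyethyl)-13-hydroxy-1,1-dimethoxy-6,10,14-trimethylpentadeca-5,8,14-trien-7-yl 3-methylbut-2-enoate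
Conditions: Cp2TiCl2 (2.5 equiv), Zn dust, THF, 23 °C (gives Cp2TiCl); then 22; dil. HCl/aq. NaH2PO4 work-up
Reagents that add atoms: none
Why: Titanocene-mediated epoxide opening (Nugent–RajanBabu), in which Cp2TiCl cleaves the tertiary C–O bond, a second Cp2TiCl traps the radical and β-hydride elimination from a methyl group gives the isopropenyl carbinol with the C–O stereocentre retained as S, while ester, acetals and alkenes are tolerated.

**Step 11**
Reactants: 23
Product: 24 (1R,2E,4S,7S)-1-[(2S,3S)-3-(4,4-dimethoxybutyl)-2-methyloxiran-2-yl]-4-(2,2-dimethoxyethyl)-7-hydroxy-4,8-dimethylnona-2,8-dien-1-yl 3-methylbut-2-enoate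
Conditions: L-fructose-derived Shi ketone (30 mol%), KHSO5 (1.3 equiv, as 2KHSO5·KHSO4·K2SO4), K2CO3, Bu4NHSO4, MeCN–(MeO)2CH2–aq. Na2B4O7 buffer (pH 10.5), −10 °C
Reagents that add atoms: potassium peroxymonosulfate, [K+].[O-]S(=O)(=O)OO
Why: Shi epoxidation of the Z-trisubstituted C5=C6 alkene, the most nucleophilic one left (the others are conjugated, 1,1-disubstituted or a hindered disubstituted alkene), which is stereospecific so C4 and C7 stay cis on the oxirane and, by the spiro transition-state model, gives (5S,6S) with the same ketone enantiomer under catalyst control.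

**Step 12**
Reactants: 24
Product: 25 (1R,2E,4S,7S)-7-hydroxy-4,8-dimethyl-1-[(2S,3S)-2-methyl-3-(4-oxobutyl)oxiran-2-yl]-4-(2-oxoethyl)nona-2,8-dien-1-yl 3-methylbut-2-enoate
Conditions: PPTS (0.3 equiv), acetone–H2O (9:1), 35 °C
Reagents that add atoms: water, O
Why: Acid-catalysed acetal hydrolysis frees both aldehydes, the epoxide being deactivated towards acid opening by the adjacent acyloxy group at this mild pH.

**Step 13**
Reactants: 25
Product: 27 (1S,2R,3E,5S,7E,11S)-8-formyl-5-[(3S)-3-hydroxy-4-methylpent-4-en-1-yl]-1,5-dimethyl-12-oxabicyclo[9.1.0]dodeca-3,7-dien-2-yl 3-methylbut-2-enoate, via aldol 26 (not isolated)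
Conditions: Bn2NH·CF3CO2H (40 mol%), 4 Å MS, toluene, 60 °C, 25 added by syringe pump over 12 h (final 1 mM)
Reagents that add atoms: none
Why: Proposed new method: the bulky secondary ammonium salt forms the enamine only at the unhindered C12 aldehyde (the α-carbon C11 of the other aldehyde is neopentyl and inert as a nucleophile), this enamine attacks the C10 aldehyde or its iminium across a chain pre-organised by the quaternary centre, the E-alkene and the cis-epoxide, and irreversible dehydration of aldol 26 gives the conjugated (E)-enal, the only geometry that keeps C8 and C11 cis in the ring; the closest known reactions are amine-salt-catalysed aldol condensations of dialdehydes to five- and six-membered cycloalkene carbaldehydes and base-mediated macrocyclic aldol condensations of diketones, whereas a catalytic enamine closure of an eleven-membered carbocycle between two different enolisable aldehydes has not been shown.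

**Step 14**
Reactants: 27
Product: 28 (1S,2R,3E,5S,7E,11S)-8-(hydroxymethyl)-5-[(3S)-3-hydroxy-4-methylpent-4-en-1-yl]-1,5-dimethyl-12-oxabicyclo[9.1.0]dodeca-3,7-dien-2-yl 3-methylbut-2-enoate (target)
Conditions: NaBH4, CeCl3·7H2O, MeOH, −40 °C
Reagents that add atoms: none
Why: Luche reduction, which reduces the enal 1,2 to the primary allylic alcohol within minutes and leaves the senecioate, the epoxide and all alkenes untouched, creating no new stereocentre.

**Compound list**
1 | citral, 3,7-dimethylocta-2,6-dienal (E/Z mixture, E drawn) | CC(C)=CCC/C(C)=C/C=O | starting material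
2 | nitromethane | C[N+](=O)[O-] | starting material
3 | (S)-3,7-dimethyl-3-(nitromethyl)oct-6-enal | CC(C)=CCC[C@@](C)(CC=O)C[N+](=O)[O-] | intermediate (not isolated)
4 | (S)-8,8-dimethoxy-2,6-dimethyl-6-(nitromethyl)oct-2-ene | CC(C)=CCC[C@@](C)(CC(OC)OC)C[N+](=O)[O-] | intermediate
5 | sodium nitronate of 4 | CC(C)=CCC[C@@](C)(CC(OC)OC)C=[N+]([O-])[O-].[Na+] | intermediate (not isolated)
6 | (S)-2-(2,2-dimethoxyethyl)-2,6-dimethylhept-5-enal | CC(C)=CCC[C@@](C)(CC(OC)OC)C=O | intermediate
7 | diethyl {2-[methoxy(methyl)amino]-2-oxoethyl}phosphonate | CCOP(=O)(CC(=O)N(C)OC)OCC | starting material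
8 | (2E,4S)-4-(2,2-dimethoxyethyl)-N-methoxy-N,4,8-trimethylnona-2,7-dienamide | CC(C)=CCC[C@@](C)(CC(OC)OC)/C=C/C(=O)N(C)OC | intermediate
9 | methyl 5,5-dimethoxypentanoate | COC(=O)CCCC(OC)OC | starting material
10 | 5,5-dimethoxypentanal | O=CCCCC(OC)OC | intermediate
11 | ethyltriphenylphosphonium iodide | CC[P+](c1ccccc1)(c1ccccc1)c1ccccc1.[I-] | starting material
12 | ethylidenetriphenylphosphorane | CC=P(c1ccccc1)(c1ccccc1)c1ccccc1 | intermediate (not isolated)
13 | (1-iodoethyl)triphenylphosphonium iodide (racemic) | CC(I)[P+](c1ccccc1)(c1ccccc1)c1ccccc1.[I-] | intermediate (not isolated)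
14 | (1-iodoethylidene)triphenylphosphorane | CC(I)=P(c1ccccc1)(c1ccccc1)c1ccccc1 | intermediate (not isolated)
15 | (Z)-6-iodo-1,1-dimethoxyhept-5-ene | C/C(I)=C/CCCC(OC)OC | intermediate
16 | (7,7-dimethoxyhept-2-en-2-yl)lithium, Li cis to the chain (geometry of 15 retained) | C/C([Li])=C/CCCC(OC)OC | intermediate (not isolated)
17 | lithium N-methoxy-N-methyl hemiaminal adduct of 16 and 8 (new carbon unassigned) | CC(C)=CCC[C@@](C)(CC(OC)OC)/C=C/C(O[Li])(N(C)OC)/C(C)=C\CCCC(OC)OC | intermediate (not isolated)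
18 | (5Z,8E,10S)-10-(2,2-dimethoxyethyl)-1,1-dimethoxy-6,10,14-trimethylpentadeca-5,8,13-trien-7-one | CC(C)=CCC[C@@](C)(CC(OC)OC)/C=C/C(=O)/C(C)=C\CCCC(OC)OC | intermediate
19 | (5Z,8E,10S)-10-(2,2-dimethoxyethyl)-12-[(2S)-3,3-dimethyloxiran-2-yl]-1,1-dimethoxy-6,10-dimethyldodeca-5,8-dien-7-one | CC1(C)O[C@H]1CC[C@@](C)(CC(OC)OC)/C=C/C(=O)/C(C)=C\CCCC(OC)OC | intermediate
20 | (5Z,7R,8E,10S)-10-(2,2-dimethoxyethyl)-12-[(2S)-3,3-dimethyloxiran-2-yl]-1,1-dimethoxy-6,10-dimethyldodeca-5,8-dien-7-ol | CC1(C)O[C@H]1CC[C@@](C)(CC(OC)OC)/C=C/[C@@H](O)/C(C)=C\CCCC(OC)OC | intermediate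
21 | 3-methylbut-2-enoyl chloride | CC(C)=CC(=O)Cl | starting material
22 | 3-methylbut-2-enoate of 20 | CC1(C)O[C@H]1CC[C@@](C)(CC(OC)OC)/C=C/[C@@H](OC(=O)C=C(C)C)/C(C)=C\CCCC(OC)OC | intermediate
23 | (5Z,7R,8E,10S,13S)-10-(2,2-dimethoxyethyl)-13-hydroxy-1,1-dimethoxy-6,10,14-trimethylpentadeca-5,8,14-trien-7-yl 3-methylbut-2-enoate | C=C(C)[C@@H](O)CC[C@@](C)(CC(OC)OC)/C=C/[C@@H](OC(=O)C=C(C)C)/C(C)=C\CCCC(OC)OC | intermediate
24 | (1R,2E,4S,7S)-1-[(2S,3S)-3-(4,4-dimethoxybutyl)-2-methyloxiran-2-yl]-4-(2,2-dimethoxyethyl)-7-hydroxy-4,8-dimethylnona-2,8-dien-1-yl 3-methylbut-2-enoate | C=C(C)[C@@H](O)CC[C@@](C)(CC(OC)OC)/C=C/[C@@H](OC(=O)C=C(C)C)[C@@]1(C)O[C@H]1CCCC(OC)OC | intermediate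
25 | (1R,2E,4S,7S)-7-hydroxy-4,8-dimethyl-1-[(2S,3S)-2-methyl-3-(4-oxobutyl)oxiran-2-yl]-4-(2-oxoethyl)nona-2,8-dien-1-yl 3-methylbut-2-enoate | C=C(C)[C@@H](O)CC[C@@](C)(CC=O)/C=C/[C@@H](OC(=O)C=C(C)C)[C@@]1(C)O[C@H]1CCCC=O | intermediate
26 | (1S,2R,3E,5S,11S)-8-formyl-7-hydroxy-5-[(3S)-3-hydroxy-4-methylpent-4-en-1-yl]-1,5-dimethyl-12-oxabicyclo[9.1.0]dodec-3-en-2-yl 3-methylbut-2-enoate (mixture at C7 and C8 of this name) | C=C(C)[C@@H](O)CC[C@]1(C)/C=C/[C@@H](OC(=O)C=C(C)C)[C@@]2(C)O[C@H]2CCC(C=O)C(O)C1 | intermediate (not isolated)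
27 | (1S,2R,3E,5S,7E,11S)-8-formyl-5-[(3S)-3-hydroxy-4-methylpent-4-en-1-yl]-1,5-dimethyl-12-oxabicyclo[9.1.0]dodeca-3,7-dien-2-yl 3-methylbut-2-enoate | C=C(C)[C@@H](O)CC[C@]1(C)/C=C/[C@@H](OC(=O)C=C(C)C)[C@@]2(C)O[C@H]2CC/C(C=O)=C\C1 | intermediate
28 | (1S,2R,3E,5S,7E,11S)-8-(hydroxymethyl)-5-[(3S)-3-hydroxy-4-methylpent-4-en-1-yl]-1,5-dimethyl-12-oxabicyclo[9.1.0]dodeca-3,7-dien-2-yl 3-methylbut-2-enoate | C=C(C)[C@@H](O)CC[C@]1(C)/C=C/[C@@H](OC(=O)C=C(C)C)[C@@]2(C)O[C@H]2CC/C(CO)=C\C1 | target

**Count and risks**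
Total: 14 steps. Longest linear sequence: 12 steps (1, 2, 3, 6, 7, 8, 9, 10, 11, 12, 13, 14 from citral).

Step 13 (the proposed ring closure) is the most likely to fail: intermolecular self-condensation of the unhindered aldehyde or condensation through the wrong enamine can outrun closure of the medium ring. The fallback uses known chemistry, sets out from 25 and comes back at 27. The unhindered aldehyde of 25 is α-brominated (NBS, cat. racemic 2,5-diphenylpyrrolidine, CH2Cl2, −40 °C; the neopentyl α-position of the other aldehyde reacts far more slowly) to give the α-bromo dialdehyde F1. PPh3 in toluene displaces bromide to give the α-formylalkyl-triphenylphosphonium bromide F2, and Et3N converts it into the formyl-stabilised ylide F3. Heating F3 at 1 mM in toluene closes the ring by intramolecular Wittig olefination of the C10 aldehyde, and the stabilised ylide gives the same (E)-enal 27.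

Step 11 is the second risk: the Shi epoxidation must pick one of four alkenes in a crowded Z-allylic ester, the C4 stereocentre may be mismatched with the catalyst, and the resulting epoxide then has to survive the acidic step 12. The fallback sets out from 23 and comes back at 27. The acetals of 23 are hydrolysed first (PPTS, wet acetone; no epoxide is present yet) to the triene dialdehyde F4. The ring is closed as in step 13, through the aldol F5, to the macrocyclic trienal F6. The Shi epoxidation with the same ketone is run last: in F6 the C9=C10 alkene is an enal and inert, the Z-trisubstituted C5=C6 alkene is the only electron-rich ring alkene, and the rigid ring adds a peripheral-attack bias to catalyst control, giving 27.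

Step 2 is the third risk: Nef reactions of primary nitro compounds to aldehydes are capricious, and the acetal must survive the buffered TiCl3. The fallback sets out from 4 and comes back at 6. The nitro group is reduced with LiAlH4 (Et2O, 0 °C) to the primary amine F7, which is converted to the aldehyde by Rapoport transamination (4-formyl-1-methylpyridinium benzenesulfonate, then DBU, then pH 5 aqueous work-up). This gives 6 without a nitronate or low-valent titanium.

**Further compounds**
F1 | step 13 | α-bromo dialdehyde: 25 with Br on C9 (both epimers) | C=C(C)[C@@H](O)CC[C@@](C)(CC=O)/C=C/[C@@H](OC(=O)C=C(C)C)[C@@]1(C)O[C@H]1CCC(Br)C=O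
F2 | step 13 | α-formylalkyl-triphenylphosphonium bromide: 25 with Ph3P+ on C9 | C=C(C)[C@@H](O)CC[C@@](C)(CC=O)/C=C/[C@@H](OC(=O)C=C(C)C)[C@@]1(C)O[C@H]1CCC(C=O)[P+](c1ccccc1)(c1ccccc1)c1ccccc1.[Br-]
F3 | step 13 | formyl-stabilised ylide: 25 with C9=PPh3 | C=C(C)[C@@H](O)CC[C@@](C)(CC=O)/C=C/[C@@H](OC(=O)C=C(C)C)[C@@]1(C)O[C@H]1CCC(C=O)=P(c1ccccc1)(c1ccccc1)c1ccccc1
F4 | step 11 | (5Z,7R,8E,10S,13S)-13-hydroxy-6,10,14-trimethyl-1-oxo-10-(2-oxoethyl)pentadeca-5,8,14-trien-7-yl 3-methylbut-2-enoate | C=C(C)[C@@H](O)CC[C@@](C)(CC=O)/C=C/[C@@H](OC(=O)C=C(C)C)/C(C)=C\CCCC=O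
F5 | step 11 | eleven-membered-ring aldol from F4 (C9–C10 bond formed, C9/C10 mixture, C5=C6 alkene in place of the epoxide) | C=C(C)[C@@H](O)CC[C@]1(C)/C=C/[C@@H](OC(=O)C=C(C)C)/C(C)=C\CCC(C=O)C(O)C1
F6 | step 11 | macrocyclic trienal: 27 with the Z C5=C6 alkene in place of the epoxide | C=C(C)[C@@H](O)CC[C@]1(C)/C=C/[C@@H](OC(=O)C=C(C)C)/C(C)=C\CC/C(C=O)=C\C1
F7 | step 2 | (S)-2-(2,2-dimethoxyethyl)-2,6-dimethylhept-5-en-1-amine | CC(C)=CCC[C@@](C)(CC(OC)OC)CN
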